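The whole plan rests on taking C9 out of ring B (C5–C6–C7–C8–C9–C10; ring A is C1–C2–C3–C4–C5–C10). C9 is the oxygen-bearing carbon flanked by the C8 carbonyl and the ring-fusion methine C10, which lets it be brought in as a one-carbon O,S-acetal anion that adds to the C8 ketone of a cis-hydrindanone. A single copper-triggered semipinacol shift then transfers C10 from C8 to C9: it forms the C9–C10 bond, enlarges the five-membered ring to ring B, restores the C8 ketone and leaves C9 oxygenated. The precursor is the tertiary C8 carbinol that carries a CH(OPMB)(SPh) group, with the C3 oxygen silylated and C7 still a methylene.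

Key step: step 14

Remark: eremophilane numbering (C1–C15) is used for every intermediate, α/β refer to the drawing in which the C5 methyl is β, and 1,4-dioxaspiro[4.5]dec-6-en-8-one, (phenylselanyl)acetaldehyde diethyl acetal, tigloyl chloride and 3-methylbut-2-enoyl chloride are taken as catalogue compounds.

Step 1
Reactants: 1 ketal enone 1,4-dioxaspiro[4.5]dec-6-en-8-one
Product: 2 allylic alcohol (R)-1,4-dioxaspiro[4.5]dec-6-en-8-ol
Conditions: RuCl[(R,R)-TsDPEN](p-cymene) (1 mol %), HCO2H/Et3N (5:2), CH2Cl2, rt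
Reagents that add atoms: none
Why: Noyori asymmetric transfer hydrogenation reduces the enone carbonyl in the 1,2-sense, and the (R,R)-catalyst should give the (R)-carbinol (the future C3) because the ring alkene takes the place that the aryl group takes in aryl ketones.

Step 2
Reactants: 2 allylic alcohol (R)-1,4-dioxaspiro[4.5]dec-6-en-8-ol
Product: 3 silyl ether (R)-8-(tert-butyldimethylsilyloxy)-1,4-dioxaspiro[4.5]dec-6-ene
Conditions: TBSCl, imidazole, DMF, rt
Reagents that add atoms: tert-butyldimethylsilyl chloride, CC(C)(C)[Si](C)(C)Cl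
Why: Imidazole-promoted silylation of a secondary alcohol is routine and gives a C3 ether that should last until step 16.

Step 3
Reactants: 3 silyl ether (R)-8-(tert-butyldimethylsilyloxy)-1,4-dioxaspiro[4.5]dec-6-ene
Product: 4 enone (R)-4-(tert-butyldimethylsilyloxy)cyclohex-2-en-1-one
Conditions: PPTS (cat.), acetone/H2O, 55 °C
Reagents that add atoms: water, O
Why: Acid-catalysed ketal hydrolysis with a weak pyridinium acid should free the ketone without cleaving or eliminating the secondary silyl ether.

Step 4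
Reactants: 4 enone (R)-4-(tert-butyldimethylsilyloxy)cyclohex-2-en-1-one
Product: 5 iodoenone (R)-4-(tert-butyldimethylsilyloxy)-2-iodocyclohex-2-en-1-one
Conditions: I2, pyridine, CH2Cl2, 0 °C → rt
Reagents that add atoms: iodine, II
Why: Pyridine-mediated α-iodination of a cyclic enone (conjugate addition of pyridine, iodination of the enolate, elimination) is selective for the α-vinylic position and does not touch C3.

Step 5
Reactants: 5 iodoenone (R)-4-(tert-butyldimethylsilyloxy)-2-iodocyclohex-2-en-1-one
Product: 6 methyl enone (R)-4-(tert-butyldimethylsilyloxy)-2-methylcyclohex-2-en-1-one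
Conditions: MeZnCl, Pd(PPh3)4 (5 mol %), THF, 0 °C → rt
Reagents that add atoms: methylzinc chloride, C[Zn]Cl
Why: Negishi coupling of an α-iodoenone proceeds by oxidative addition of zerovalent palladium into the C–I bond, and the organozinc halide is too unreactive to add to the enone itself.

Step 6
Reactants: 7 (phenylselanyl)acetaldehyde diethyl acetal
Product: 8 (phenylselanyl)acetaldehyde
Conditions: 1 M aq. HCl, THF, rt; used at once
Reagents that add atoms: water, O
Why: Acid-catalysed acetal hydrolysis releases the aldehyde that serves as a vinyl cation equivalent in steps 7 and 8.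

Step 7
Reactants: 6 methyl enone (R)-4-(tert-butyldimethylsilyloxy)-2-methylcyclohex-2-en-1-one; 8 (phenylselanyl)acetaldehyde
Product: 10 hydroxy selenide (2S,3R,4R)-4-(tert-butyldimethylsilyloxy)-2-[1-hydroxy-2-(phenylselanyl)ethyl]-2,3-dimethylcyclohexan-1-one, via lithium enolate 9 (not isolated)
Conditions: Me2CuLi (1.1 equiv, from MeLi and CuI), Et2O, −78 → −40 °C; then 8, THF, −78 °C; aq. NH4Cl at −78 °C
Reagents that add atoms: lithium dimethylcuprate, [Li+].C[Cu-]C (made in the flask from methyllithium, [Li]C, and CuI)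
Why: Tandem cuprate conjugate addition and aldol trapping should place the C4 methyl anti to the C3 silyloxy group and then bring the aldehyde onto C5 anti to that new methyl, which sets the quaternary C5 with its methyl cis to the C4 methyl, while the side-chain carbinol centre is lost in step 8.

Step 8
Reactants: 10 hydroxy selenide (2S,3R,4R)-4-(tert-butyldimethylsilyloxy)-2-[1-hydroxy-2-(phenylselanyl)ethyl]-2,3-dimethylcyclohexan-1-one
Product: 11 vinyl ketone (2R,3R,4R)-4-(tert-butyldimethylsilyloxy)-2-ethenyl-2,3-dimethylcyclohexan-1-one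
Conditions: MsCl, Et3N, CH2Cl2, 0 °C → rt
Reagents that add atoms: none
Why: Mesylation followed by selenium-assisted anti elimination through an episelenonium ion (the β-hydroxy selenide to alkene conversion) should give the C5 vinyl group without a free carbocation next to the quaternary centre.

Step 9
Reactants: 11 vinyl ketone (2R,3R,4R)-4-(tert-butyldimethylsilyloxy)-2-ethenyl-2,3-dimethylcyclohexan-1-one
Product: 12 enol ether tert-butyl{[(1R,2R,3R)-3-ethenyl-4-(methoxymethylidene)-2,3-dimethylcyclohexyl]oxy}dimethylsilane (E/Z mixture)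
Conditions: Ph3P(CH2OMe)Cl, KOt-Bu, THF, 0 °C; then 11, rt → 45 °C
Reagents that add atoms: (methoxymethyl)triphenylphosphonium chloride, [Cl-].COC[P+](c1ccccc1)(c1ccccc1)c1ccccc1
Why: Wittig methoxymethylenation adds the future C8 to the C10 carbonyl, a reaction that tolerates an α-quaternary cyclohexanone when the reactive non-stabilised ylide is used in excess.

Step 10
Reactants: 12 enol ether tert-butyl{[(1R,2R,3R)-3-ethenyl-4-(methoxymethylidene)-2,3-dimethylcyclohexyl]oxy}dimethylsilane
Product: 13 aldehyde (2R,3R,4R)-4-(tert-butyldimethylsilyloxy)-2-ethenyl-2,3-dimethylcyclohexane-1-carbaldehyde (C10 epimers)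
Conditions: Cl3CCO2H, CH2Cl2/H2O, 0 °C → rt
Reagents that add atoms: water, O
Why: Mild acid hydrolysis of the enol ether gives the C10 formyl group with the silyl ether intact, and both C10 epimers can be carried on because C10 is corrected in step 11.

Step 11
Reactants: 13 aldehyde (2R,3R,4R)-4-(tert-butyldimethylsilyloxy)-2-ethenyl-2,3-dimethylcyclohexane-1-carbaldehyde
Product: 15 cis-hydrindanone (3aR,4R,5R,7aS)-5-(tert-butyldimethylsilyloxy)-3a,4-dimethyloctahydro-1H-inden-1-one, via C10-epimeric hydrindanone mixture 14 (not isolated)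
Conditions: [Rh(nbd)(dppe)]BF4 (5 mol %), H2 then Ar, CH2Cl2, rt; then NaOMe (0.2 equiv), MeOH, rt
Reagents that add atoms: none
Why: Cationic rhodium–dppe catalysed intramolecular hydroacylation of the 4-pentenal unit (acyl–Rh–H formation, insertion of the C6=C7 vinyl group, reductive elimination forming C7–C8) should close the cyclopentanone from either C10 epimer, and the methoxide equilibration then sets C10 as the cis-fused epimer, which is the more stable one when the angular methyl sits β to the carbonyl.

Step 12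
Reactants: 16 4-methoxybenzyl alcohol; 17 chloromethyl phenyl sulfide
Product: 18 4-methoxybenzyl (phenylsulfanyl)methyl ether
Conditions: NaH, THF, 0 °C; then 17, NaI (cat.), rt
Reagents that add atoms: none
Why: Williamson etherification with an α-chloro sulfide, the same reaction that makes (methylthio)methyl ethers, gives the O,S-acetal in one step.

Step 13
Reactants: 18 4-methoxybenzyl (phenylsulfanyl)methyl ether; 15 cis-hydrindanone (3aR,4R,5R,7aS)-5-(tert-butyldimethylsilyloxy)-3a,4-dimethyloctahydro-1H-inden-1-one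
Product: 20 cis-hydrindanol (1R,3aR,4R,5R,7aS)-5-(tert-butyldimethylsilyloxy)-1-{[(4-methoxybenzyl)oxy](phenylsulfanyl)methyl}-3a,4-dimethyloctahydro-1H-inden-1-ol (C9 epimers), via lithiated sulfide 19 (not isolated)
Conditions: n-BuLi, THF, −78 → −40 °C; then 15, −78 °C; aq. NH4Cl
Reagents that add atoms: none
Why: α-Lithiation takes place at the methylene flanked by sulfur and oxygen, and 1,2-addition of this carbanion to the C8 carbonyl, expected from the convex face, gives the carbinol whose C8 and C9 configurations need no control because C8 becomes the carbonyl carbon and C9 is equilibrated in step 14.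

Step 14
Reactants: 20 cis-hydrindanol (1R,3aR,4R,5R,7aS)-5-(tert-butyldimethylsilyloxy)-1-{[(4-methoxybenzyl)oxy](phenylsulfanyl)methyl}-3a,4-dimethyloctahydro-1H-inden-1-ol
Product: 23 cis-decalinone (1R,4aR,5R,6R,8aS)-6-(tert-butyldimethylsilyloxy)-1-[(4-methoxybenzyl)oxy]-4a,5-dimethyloctahydronaphthalen-2(1H)-one (3α-OTBS, 9β-OPMB, 8-oxo), via oxocarbenium ion 21 (not isolated), via C9-epimeric ketone mixture 22 (not isolated)
Conditions: (CuOTf)2·C6H6 (1.5 equiv Cu), i-Pr2NEt (2 equiv), toluene, 0 °C → rt; filtration; K2CO3 (0.2 equiv), MeOH, rt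
Reagents that add atoms: none
Why: Proposed new method: CuOTf takes benzenethiolate from the O,S-acetal carbon, which leaves an oxocarbenium ion at C9 beside the free C8 hydroxyl, and the C8–C10 bond then shifts to C9 while the hydroxyl becomes the C8 carbonyl, the closest known reaction type being the thiophile-triggered semipinacol ring enlargement of ketone adducts of bis(phenylthio)methyllithium together with the related α-ketol ring enlargement, whereas an α-alkoxy cation of this kind is an extrapolation. Ring B is closed by enlargement of the five-membered ring through this 1,2-shift and not by an end-to-end cyclisation, so no exo or endo rule has to be met. The two C9 epimers of 20 converge on one cation, the migrating C10 keeps its configuration and so carries the cis ring fusion into the decalin, and the new C9 centre is settled by the carbonate equilibration, which places the OPMB group equatorial (9β) because the axial 9α position is 1,3-diaxial to the C4–C5 bond. The selectivity that is needed is migration of C10 instead of C7, and it rests on the higher migratory aptitude of the more substituted C10 methine over the C7 methylene, which is why C7 stays a bare methylene until step 15. A benzyl-type ether is chosen for the C9 oxygen because an acetal-type ether would offer the Lewis acid a second ionisable carbon, and the amine buffer keeps triflic acid from ionising the tertiary alcohol.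

Step 15
Reactants: 23 cis-decalinone (3α-OTBS, 9β-OPMB, 8-oxo); 24 2-bromopropene
Product: 28 isopropenyl ketone (1R,3R,4aR,5R,6R,8aS)-6-(tert-butyldimethylsilyloxy)-1-[(4-methoxybenzyl)oxy]-4a,5-dimethyl-3-(prop-1-en-2-yl)octahydronaphthalen-2(1H)-one (7β-isopropenyl), via lithium enolate 25 (not isolated), via lithium dienolate 26 (not isolated), via C7-epimeric ketone mixture 27 (not isolated)
Conditions: LiN(SiMe3)2 (2.2 equiv), THF, −78 °C; Pd(OAc)2 (5 mol %), P(t-Bu)3 (10 mol %), 24 (1.3 equiv), toluene, −78 °C → rt; AcOH, −78 °C; then DBU (0.1 equiv), CH2Cl2, 0 °C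
Reagents that add atoms: none
Why: Kinetic deprotonation at the C7 methylene and palladium-catalysed α-alkenylation of the ketone enolate (oxidative addition of the alkenyl bromide to zerovalent palladium, enolate transfer, reductive elimination) should attach the isopropenyl group, after which α-protonation of the dienolate and a short DBU equilibration should put it equatorial (7β), since epimerisation at the doubly activated C7–H is faster than movement of the double bond into conjugation.

Step 16
Reactants: 28 isopropenyl ketone (7β-isopropenyl, 3α-OTBS, 9β-OPMB)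
Product: 29 C3 alcohol (1R,3R,4aR,5R,6R,8aS)-6-hydroxy-1-[(4-methoxybenzyl)oxy]-4a,5-dimethyl-3-(prop-1-en-2-yl)octahydronaphthalen-2(1H)-one
Conditions: HF·pyridine, pyridine, THF, 0 °C → rt
Reagents that add atoms: none
Why: Buffered HF desilylation removes the secondary silyl ether without base, so the β,γ-unsaturated ketone and the benzyl-type ether should be unaffected.

Step 17
Reactants: 29 C3 alcohol; 30 tigloyl chloride, (E)-2-methylbut-2-enoyl chloride
Product: 31 C3 tiglate (1R,3R,4aR,5R,6R,8aS)-configured 3α-tigloyloxy-9β-(4-methoxybenzyloxy)-10βH-eremophil-11-en-8-one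
Conditions: 30, pyridine, DMAP (cat.), CH2Cl2, 0 °C → rt
Reagents that add atoms: none
Why: DMAP-catalysed acylation of the equatorial C3 hydroxyl installs the tiglate, whose (E) double bond is the stable geometry and should not isomerise.

Step 18
Reactants: 31 C3 tiglate (9β-OPMB)
Product: 32 C9 alcohol 3α-tigloyloxy-9β-hydroxy-10βH-eremophil-11-en-8-one
Conditions: DDQ, CH2Cl2/pH 7 buffer, 0 °C → rt
Reagents that add atoms: none
Why: Oxidative cleavage of the 4-methoxybenzyl ether by DDQ (benzylic hydride abstraction, then hydrolysis) is neutral and should leave the ester, the ketone and the isopropenyl group alone.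

Step 19
Reactants: 32 C9 alcohol; 33 3-methylbut-2-enoyl chloride
Product: 34 target (3R,4R,5R,7R,9R,10S)-3α-tigloyloxy-9β-(3-methylbut-2-enoyloxy)-10βH-eremophil-11-en-8-one
Conditions: 33, pyridine, DMAP (cat.), CH2Cl2, 0 °C
Reagents that add atoms: none
Why: Acylation of the C9 hydroxyl with the acid chloride in pyridine, chosen over a trialkylamine to avoid vinylketene formation and deconjugation, completes the target with C9 in its equatorial and thermodynamically preferred configuration.

Compound list
1 | 1,4-dioxaspiro[4.5]dec-6-en-8-one | O=C1C=CC2(CC1)OCCO2 | starting material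
2 | (R)-1,4-dioxaspiro[4.5]dec-6-en-8-ol | O[C@H]1C=CC2(CC1)OCCO2 | intermediate
3 | (R)-8-(tert-butyldimethylsilyloxy)-1,4-dioxaspiro[4.5]dec-6-ene | CC(C)(C)[Si](C)(C)O[C@H]1C=CC2(CC1)OCCO2 | intermediate
4 | (R)-4-(tert-butyldimethylsilyloxy)cyclohex-2-en-1-one | CC(C)(C)[Si](C)(C)O[C@H]1C=CC(=O)CC1 | intermediate
5 | (R)-4-(tert-butyldimethylsilyloxy)-2-iodocyclohex-2-en-1-one | CC(C)(C)[Si](C)(C)O[C@H]1C=C(I)C(=O)CC1 | intermediate
6 | (R)-4-(tert-butyldimethylsilyloxy)-2-methylcyclohex-2-en-1-one | CC(C)(C)[Si](C)(C)O[C@H]1C=C(C)C(=O)CC1 | intermediate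
7 | (phenylselanyl)acetaldehyde diethyl acetal | CCOC(C[Se]c1ccccc1)OCC | starting material
8 | (phenylselanyl)acetaldehyde | O=CC[Se]c1ccccc1 | intermediate
9 | lithium (3R,4R)-4-(tert-butyldimethylsilyloxy)-2,3-dimethylcyclohex-1-en-1-olate (formed in the flask) | [Li]OC1=C(C)[C@@H](C)[C@H](O[Si](C)(C)C(C)(C)C)CC1 | intermediate
10 | (2S,3R,4R)-4-(tert-butyldimethylsilyloxy)-2-[1-hydroxy-2-(phenylselanyl)ethyl]-2,3-dimethylcyclohexan-1-one (carbinol epimers) | OC(C[Se]c1ccccc1)[C@]1(C)[C@@H](C)[C@H](O[Si](C)(C)C(C)(C)C)CCC1=O | intermediate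
11 | (2R,3R,4R)-4-(tert-butyldimethylsilyloxy)-2-ethenyl-2,3-dimethylcyclohexan-1-one | C=C[C@]1(C)[C@@H](C)[C@H](O[Si](C)(C)C(C)(C)C)CCC1=O | intermediate
12 | tert-butyl{[(1R,2R,3R)-3-ethenyl-4-(methoxymethylidene)-2,3-dimethylcyclohexyl]oxy}dimethylsilane (E/Z mixture) | C=C[C@]1(C)[C@@H](C)[C@H](O[Si](C)(C)C(C)(C)C)CCC1=COC | intermediate
13 | (2R,3R,4R)-4-(tert-butyldimethylsilyloxy)-2-ethenyl-2,3-dimethylcyclohexane-1-carbaldehyde (C10 epimers) | C=C[C@]1(C)[C@@H](C)[C@H](O[Si](C)(C)C(C)(C)C)CCC1C=O | intermediate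
14 | (3aR,4R,5R)-5-(tert-butyldimethylsilyloxy)-3a,4-dimethyloctahydro-1H-inden-1-one, mixture of ring-fusion (C10) epimers (formed in the flask) | O=C1CC[C@@]2(C)C1CC[C@@H](O[Si](C)(C)C(C)(C)C)[C@@H]2C | intermediate
15 | (3aR,4R,5R,7aS)-5-(tert-butyldimethylsilyloxy)-3a,4-dimethyloctahydro-1H-inden-1-one (cis-fused) | O=C1CC[C@@]2(C)[C@@H]1CC[C@@H](O[Si](C)(C)C(C)(C)C)[C@@H]2C | intermediate
16 | 4-methoxybenzyl alcohol | COc1ccc(CO)cc1 | starting material
17 | chloromethyl phenyl sulfide | ClCSc1ccccc1 | starting material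
18 | 4-methoxybenzyl (phenylsulfanyl)methyl ether | COc1ccc(COCSc2ccccc2)cc1 | intermediate
19 | [(4-methoxybenzyl)oxy](phenylsulfanyl)methyllithium (formed in the flask) | COc1ccc(COC([Li])Sc2ccccc2)cc1 | intermediate
20 | (1R,3aR,4R,5R,7aS)-5-(tert-butyldimethylsilyloxy)-1-{[(4-methoxybenzyl)oxy](phenylsulfanyl)methyl}-3a,4-dimethyloctahydro-1H-inden-1-ol (C9 epimers; C8 drawn for convex-face addition) | C1C[C@@]2(C)[C@H](CC[C@@H](O[Si](C)(C)C(C)(C)C)[C@@H]2C)[C@@]1(O)C(OCc1ccc(OC)cc1)Sc1ccccc1 | intermediate
21 | C9 oxocarbenium ion of 20 after loss of benzenethiolate (formed in the flask) | C1C[C@@]2(C)[C@H](CC[C@@H](O[Si](C)(C)C(C)(C)C)[C@@H]2C)[C@@]1(O)C=[O+]Cc1ccc(OC)cc1 | intermediate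
22 | (4aR,5R,6R,8aS)-6-(tert-butyldimethylsilyloxy)-1-[(4-methoxybenzyl)oxy]-4a,5-dimethyloctahydronaphthalen-2(1H)-one, mixture of C9 epimers (formed in the flask) | O=C1CC[C@@]2(C)[C@H](CC[C@@H](O[Si](C)(C)C(C)(C)C)[C@@H]2C)C1OCc1ccc(OC)cc1 | intermediate
23 | (1R,4aR,5R,6R,8aS)-6-(tert-butyldimethylsilyloxy)-1-[(4-methoxybenzyl)oxy]-4a,5-dimethyloctahydronaphthalen-2(1H)-one (cis-decalin, 9β-OPMB) | O=C1CC[C@@]2(C)[C@H](CC[C@@H](O[Si](C)(C)C(C)(C)C)[C@@H]2C)[C@H]1OCc1ccc(OC)cc1 | intermediate
24 | 2-bromopropene | C=C(C)Br | starting material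
25 | lithium C7–C8 enolate of 23 (formed in the flask) | [Li]OC1=CC[C@@]2(C)[C@H](CC[C@@H](O[Si](C)(C)C(C)(C)C)[C@@H]2C)[C@H]1OCc1ccc(OC)cc1 | intermediate
26 | lithium dienolate of the alkenylated ketone (formed in the flask) | [Li]OC1=C(C(C)=C)C[C@@]2(C)[C@H](CC[C@@H](O[Si](C)(C)C(C)(C)C)[C@@H]2C)[C@H]1OCc1ccc(OC)cc1 | intermediate
27 | 7-isopropenyl ketone as a mixture of C7 epimers (formed in the flask) | C=C(C)C1C[C@@]2(C)[C@H](CC[C@@H](O[Si](C)(C)C(C)(C)C)[C@@H]2C)[C@@H](OCc3ccc(OC)cc3)C1=O | intermediate
28 | (1R,3R,4aR,5R,6R,8aS)-6-(tert-butyldimethylsilyloxy)-1-[(4-methoxybenzyl)oxy]-4a,5-dimethyl-3-(prop-1-en-2-yl)octahydronaphthalen-2(1H)-one | C=C(C)[C@H]1C[C@@]2(C)[C@H](CC[C@@H](O[Si](C)(C)C(C)(C)C)[C@@H]2C)[C@@H](OCc3ccc(OC)cc3)C1=O | intermediate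
29 | (1R,3R,4aR,5R,6R,8aS)-6-hydroxy-1-[(4-methoxybenzyl)oxy]-4a,5-dimethyl-3-(prop-1-en-2-yl)octahydronaphthalen-2(1H)-one | C=C(C)[C@H]1C[C@@]2(C)[C@H](CC[C@@H](O)[C@@H]2C)[C@@H](OCc3ccc(OC)cc3)C1=O | intermediate
30 | tigloyl chloride, (E)-2-methylbut-2-enoyl chloride | C/C=C(\C)C(Cl)=O | starting material
31 | 3α-tigloyloxy-9β-(4-methoxybenzyloxy)-10βH-eremophil-11-en-8-one | C=C(C)[C@H]1C[C@@]2(C)[C@H](CC[C@@H](OC(=O)/C(C)=C/C)[C@@H]2C)[C@@H](OCc3ccc(OC)cc3)C1=O | intermediate
32 | 3α-tigloyloxy-9β-hydroxy-10βH-eremophil-11-en-8-one | C=C(C)[C@H]1C[C@@]2(C)[C@H](CC[C@@H](OC(=O)/C(C)=C/C)[C@@H]2C)[C@@H](O)C1=O | intermediate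
33 | 3-methylbut-2-enoyl chloride | CC(C)=CC(Cl)=O | starting material
34 | (3R,4R,5R,7R,9R,10S)-3α-tigloyloxy-9β-(3-methylbut-2-enoyloxy)-10βH-eremophil-11-en-8-one | C=C(C)[C@H]1C[C@@]2(C)[C@H](CC[C@@H](OC(=O)/C(C)=C/C)[C@@H]2C)[C@@H](OC(=O)C=C(C)C)C1=O | target

Total step count: 19. Longest linear sequence: 17 steps (steps 1–5, 7–11 and 13–19); steps 6 and 12 are one-step side branches.

Steps most likely to fail

Step 14. The shift may take the C7 methylene instead of C10, or the oxocarbenium ion may lose the 4-methoxybenzyl cation before the shift occurs. The fallback uses the known α-ketol ring enlargement and sets out from 15. Addition of CH2=CHMgBr in THF to the C8 ketone should give the tertiary allylic alcohol F1. Ozonolysis (O3, CH2Cl2/MeOH, −78 °C, then Me2S) should give the 8-hydroxy-8-formyl hydrindane F2. BF3·OEt2 in CH2Cl2 should then promote the α-ketol rearrangement, in which C10 moves to the formyl carbon and the reversible process should settle on the ring-enlarged, equatorial 9β-hydroxy-8-ketone F3. Protection with 4-methoxybenzyl 2,2,2-trichloroacetimidate and catalytic La(OTf)3 returns to the route at 23.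

Step 15. Proton exchange between product and enolate may cause over-alkenylation, the equilibration may drive the double bond into conjugation, or protonation at C7 may occur with poor facial selectivity. The fallback sets out from 23. The kinetic enolate 25 is trapped with acetone at −78 °C, which should form the C7–C11 bond from the convex β face and give the tertiary aldol F4. Dehydration with SOCl2 in pyridine at −20 °C, which should remove a methyl hydrogen in preference to the hindered C7 hydrogen, returns to the route at 28.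

Step 7. The enolisable seleno aldehyde may simply protonate the hindered enolate, or the quaternary aldolate may revert on work-up. The fallback sets out from 6. Conjugate addition of Me2CuLi in the presence of TMSCl should give the trimethylsilyl enol ether F5. MeLi in THF regenerates the copper-free lithium enolate 9, which is added to phenyl vinyl sulfoxide (Michael addition) to give the keto sulfoxide F6. Heating in toluene with CaCO3 (sulfoxide syn-elimination) returns to the route at 11.

Further compounds
F1 | step 14 | (1S,3aR,4R,5R,7aS)-5-(tert-butyldimethylsilyloxy)-1-ethenyl-3a,4-dimethyloctahydro-1H-inden-1-ol | C=C[C@@]1(O)CC[C@@]2(C)[C@@H]1CC[C@@H](O[Si](C)(C)C(C)(C)C)[C@@H]2C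
F2 | step 14 | 5-(tert-butyldimethylsilyloxy)-1-hydroxy-3a,4-dimethyloctahydro-1H-indene-1-carbaldehyde (same ring configuration as F1) | O=C[C@@]1(O)CC[C@@]2(C)[C@@H]1CC[C@@H](O[Si](C)(C)C(C)(C)C)[C@@H]2C
F3 | step 14 | (1R,4aR,5R,6R,8aS)-6-(tert-butyldimethylsilyloxy)-1-hydroxy-4a,5-dimethyloctahydronaphthalen-2(1H)-one | O=C1CC[C@@]2(C)[C@H](CC[C@@H](O[Si](C)(C)C(C)(C)C)[C@@H]2C)[C@H]1O
F4 | step 15 | 7β-(2-hydroxypropan-2-yl) derivative of 23 | CC(C)(O)[C@H]1C[C@@]2(C)[C@H](CC[C@@H](O[Si](C)(C)C(C)(C)C)[C@@H]2C)[C@@H](OCc3ccc(OC)cc3)C1=O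
F5 | step 7 | (3R,4R)-4-(tert-butyldimethylsilyloxy)-2,3-dimethyl-1-(trimethylsilyloxy)cyclohex-1-ene | C[Si](C)(C)OC1=C(C)[C@@H](C)[C@H](O[Si](C)(C)C(C)(C)C)CC1
F6 | step 7 | (2R,3R,4R)-4-(tert-butyldimethylsilyloxy)-2,3-dimethyl-2-[2-(phenylsulfinyl)ethyl]cyclohexan-1-one (sulfoxide epimers) | O=S(CC[C@]1(C)[C@@H](C)[C@H](O[Si](C)(C)C(C)(C)C)CCC1=O)c1ccccc1
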